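## Retrosynthetic overview

- Prostanoid numbering is used: C1 is the ester carbon, the ring is C8–C12 (C9=O, C10–Br, C12–OH), and C7 carries OAc. The C7–C8 bond is cut by an anti aldol between the C8 enolate of a 2-bromo-4-silyloxycyclopent-2-enone and methyl (Z)-7-oxohept-5-enoate. O-acetylation and desilylation end the route.
- Enabling feature: the triad C9(=O)–C10(Br)=C11H is the retron of a gem-dibromocyclopropane opening. Removing C10 and joining C9 to C11 leaves a 3-oxy-3-alkylcyclobutanone with a mirror plane through C9 and C12.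
- The carbocycle is therefore carried as the four-membered ring C8–C9–C11–C12. Enantiotopic deprotonation desymmetrises it, which makes C12 stereogenic. Insertion of CBr2 as C10 then enlarges it to the cyclopentenone.
- The cyclobutanone comes from 3-(benzyloxy)cyclobutanone by allyl addition. Both Z-alkenes (C14=C15 and C5=C6) come from catalytic Z-selective cross-metathesis.
- Ring order: cyclobutane (purchased), then bicyclo[2.1.0]pentane (transient), then cyclopentenone.

Key step: step 7

Assumption: the (R,R)-configured lithium amide is taken to abstract a proton from the CH2 group that becomes C11. If the first run shows the opposite sense, the equally available (S,S)-amine is used and nothing else changes.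

## Route

Step 1
Reactants: 1 3-(benzyloxy)cyclobutan-1-one; 2 allylmagnesium bromide
Product: 3 1-allyl-3-(benzyloxy)cyclobutan-1-ol (C1–OH and C3–OBn cis expected as the main isomer; both isomers are achiral)
Conditions: THF/Et2O, −78 → 0 °C; sat. aq. NH4Cl
Reagents that add atoms: none
Why: Grignard 1,2-addition to a strained, highly electrophilic cyclobutanone; the allyl group should enter anti to the benzyloxy group, but this relation is irrelevant because the OBn carbon becomes the carbonyl carbon C9 in step 5.

Step 2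
Reactants: 3 1-allyl-3-(benzyloxy)cyclobutan-1-ol
Product: 4 [1-allyl-3-(benzyloxy)cyclobutoxy]triethylsilane
Conditions: TESOTf, 2,6-lutidine, CH2Cl2, −78 → 0 °C
Reagents that add atoms: triethylsilyl triflate, CC[Si](CC)(CC)OS(=O)(=O)C(F)(F)F
Why: Silyl triflate with a hindered pyridine is the standard silylation of a tertiary alcohol; the cap blocks retro-aldol opening of the later β-oxy cyclobutanone and O–H capture of the carbene.

Step 3
Reactants: 4 [1-allyl-3-(benzyloxy)cyclobutoxy]triethylsilane; 5 hept-1-ene
Product: 6 {3-(benzyloxy)-1-[(2Z)-oct-2-en-1-yl]cyclobutoxy}triethylsilane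
Conditions: 5 (5 equiv), cyclometalated (N-adamantyl NHC chelate) nitrato Ru Z-selective metathesis catalyst (3 mol %), THF, 35 °C, argon sweep
Reagents that add atoms: none
Why: Z-selective olefin cross-metathesis of two terminal alkenes, in which the side-bound metallacyclobutane forces both substituents to the same side and so sets C14=C15 as Z; excess 5 and removal of ethene favour the cross product.

Step 4
Reactants: 6 {3-(benzyloxy)-1-[(2Z)-oct-2-en-1-yl]cyclobutoxy}triethylsilane
Product: 7 3-[(2Z)-oct-2-en-1-yl]-3-(triethylsilyloxy)cyclobutan-1-ol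
Conditions: Na, NH3(l)/THF, −78 °C; solid NH4Cl
Reagents that add atoms: none
Why: Dissolving-metal cleavage of the benzylic C–O bond; the isolated Z-alkene and the silyl ether are not reduced, whereas catalytic hydrogenolysis would saturate the alkene.

Step 5
Reactants: 7 3-[(2Z)-oct-2-en-1-yl]-3-(triethylsilyloxy)cyclobutan-1-ol
Product: 8 3-[(2Z)-oct-2-en-1-yl]-3-(triethylsilyloxy)cyclobutan-1-one (achiral)
Conditions: Dess–Martin periodinane, NaHCO3, CH2Cl2, 0 °C → rt
Reagents that add atoms: none
Why: Dess–Martin oxidation under buffered, non-basic conditions gives the ketone without β-elimination of the silyloxy group; the cis/trans label disappears and 8 has a mirror plane through C9 and C12.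

Step 6
Reactants: 8 3-[(2Z)-oct-2-en-1-yl]-3-(triethylsilyloxy)cyclobutan-1-one
Product: 10 (3S)-3-[(2Z)-oct-2-en-1-yl]-1,3-bis(triethylsilyloxy)cyclobut-1-ene, via lithium enolate 9 (not isolated)
Conditions: bis[(R)-1-phenylethyl]amine, n-BuLi, THF, 0 °C; then −100 °C, TESCl (internal quench), slow addition of 8; product kept cold and used directly
Reagents that add atoms: chlorotriethylsilane, CC[Si](Cl)(CC)CC
Why: Enantioselective deprotonation of a prochiral ketone by a C2-symmetric chiral lithium amide under internal silyl quench, a type established for 3-substituted cyclobutanones and 4-substituted cyclohexanones; the base picks one of the two enantiotopic CH2 groups, that carbon becomes C11, this choice alone makes C12 a stereocentre (S), and immediate O-silylation keeps the enolate from expelling the β-silanolate.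

Step 7
Reactants: 10 (3S)-3-[(2Z)-oct-2-en-1-yl]-1,3-bis(triethylsilyloxy)cyclobut-1-ene
Product: 12 (4S)-2-bromo-4-[(2Z)-oct-2-en-1-yl]-4-(triethylsilyloxy)cyclopent-2-en-1-one, via dibromobicyclo[2.1.0]pentane 11 (not isolated)
Conditions: CHBr3 (1.2 equiv), KOt-Bu (1.3 equiv), pentane, −30 °C → rt; aq. NaHCO3
Reagents that add atoms: bromoform, BrC(Br)Br
Why: Dibromocarbene, set free from bromoform by α-elimination, adds in a concerted cheletropic [2+1] step (mode of closure of the three-membered ring C9–C10–C11: suprafacial cis addition to the π bond) to C9=C11 of 10 and gives the housane 11. In 11 the central bond C9–C11 is opened at once by the thermally allowed disrotatory 2π electrocyclic process of halocyclopropanes (Woodward–Hoffmann–DePuy rule: the endo bromide leaves, the ring bonds turn inward), pushed by the C9 siloxy oxygen and by the strain of the two fused small rings, so that the four-membered ring C8–C9–C11–C12 becomes the five-membered ring C8–C9–C10–C11–C12 without any further ring closure. Bromide takes the silyl group from the resulting 1-siloxy-2-bromoallyl cation, which delivers in the same flask the ring size, C9=O, the C10=C11 double bond at the enone oxidation level, and bromine on C10 only, a halogenation that electrophilic bromine could not do in the presence of the C14=C15 alkene. The closest known reaction types are the one-carbon enlargement of cyclic silyl enol ethers to 2-halocycloalk-2-enones with dihalocarbenes and the spontaneous opening of dihalocarbene adducts of cyclobutenes to 2,3-dihalocyclopentenes. No lasting stereocentre is made: the two ring-fusion centres of 11 are flattened again whichever face the carbene takes, and C12, a spectator with four intact bonds, carries the configuration fixed in step 6 into 12. The step needs chemoselectivity for the enol ether over the Z-alkene, which the oxygen donor and the strain-raised HOMO of the cyclobutene should secure together with a near-stoichiometric carbene charge (compare the selective attack of dihalocarbenes on the enol ether bond of 1-alkoxycyclohexa-1,4-dienes), while regiochemistry is inherent because C10 can only enter between C9 and C11.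

Step 8
Reactants: 13 methyl hex-5-enoate; 14 (2Z)-but-2-ene-1,4-diol
Product: 15 methyl (5Z)-7-hydroxyhept-5-enoate
Conditions: 14 (2 equiv), Ru catechodithiolate (stereoretentive) metathesis catalyst (5 mol %), THF, 22 °C
Reagents that add atoms: none
Why: Stereoretentive cross-metathesis of a terminal alkene with (Z)-butenediol, a known entry to Z-allylic alcohols; the Z geometry of 14 is handed on to C5=C6.

Step 9
Reactants: 15 methyl (5Z)-7-hydroxyhept-5-enoate
Product: 16 methyl (5Z)-7-oxohept-5-enoate
Conditions: Dess–Martin periodinane, NaHCO3, CH2Cl2, 0 °C; short filtration, used at once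
Reagents that add atoms: none
Why: Buffered Dess–Martin oxidation of a Z-allylic alcohol runs without acid, base or nucleophile that could isomerise the Z-enal to the E-enal.

Step 10
Reactants: 12 (4S)-2-bromo-4-[(2Z)-oct-2-en-1-yl]-4-(triethylsilyloxy)cyclopent-2-en-1-one; 16 methyl (5Z)-7-oxohept-5-enoate
Product: 18 methyl (5Z,7S)-7-{(1R,2S)-4-bromo-2-[(2Z)-oct-2-en-1-yl]-5-oxo-2-(triethylsilyloxy)cyclopent-3-en-1-yl}-7-hydroxyhept-5-enoate, via lithium dienolate 17 (not isolated)
Conditions: LDA (commercial solution, 1.05 equiv), THF, −78 °C; then 16, −78 °C; AcOH/THF quench at −78 °C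
Reagents that add atoms: none
Why: Kinetic lithium enolate aldol through a Zimmerman–Traxler chair: the ring-locked E(O)-enolate should give the anti C7/C8 relation (7S), and the aldehyde should reach C8 over the face that carries the C12 oxygen, anti to the C12–C13 bond whose CH2 is the larger first atom and the better σ-donor, which places the two carbon chains trans (8R).

Step 11
Reactants: 18 methyl (5Z,7S)-7-{(1R,2S)-4-bromo-2-[(2Z)-oct-2-en-1-yl]-5-oxo-2-(triethylsilyloxy)cyclopent-3-en-1-yl}-7-hydroxyhept-5-enoate
Product: 19 methyl (5Z,7S)-7-acetoxy-7-{(1R,2S)-4-bromo-2-[(2Z)-oct-2-en-1-yl]-5-oxo-2-(triethylsilyloxy)cyclopent-3-en-1-yl}hept-5-enoate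
Conditions: Ac2O, pyridine, CH2Cl2, 0 °C (no DMAP)
Reagents that add atoms: acetic anhydride, CC(=O)OC(C)=O
Why: O-acetylation of the only free hydroxyl with retention at C7; low temperature and the absence of a stronger base are meant to keep the β-acetoxy ketone from E1cB loss of acetic acid across C7–C8.

Step 12
Reactants: 19 methyl (5Z,7S)-7-acetoxy-7-{(1R,2S)-4-bromo-2-[(2Z)-oct-2-en-1-yl]-5-oxo-2-(triethylsilyloxy)cyclopent-3-en-1-yl}hept-5-enoate
Product: 20 7-acetoxy-7,8-dihydrobromovulone I
Conditions: HF·pyridine, pyridine/THF, 0 °C → rt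
Reagents that add atoms: none
Why: Buffered HF cleavage of a triethylsilyl ether, as used for β-hydroxy ketone prostanoids; no base is present, so neither loss of acetic acid nor retro-aldol at C12 is triggered and no stereocentre is touched.

## Compound list

1 | 3-(benzyloxy)cyclobutan-1-one | O=C1CC(OCc2ccccc2)C1 | starting material
2 | allylmagnesium bromide | C=CC[Mg]Br | starting material
3 | 1-allyl-3-(benzyloxy)cyclobutan-1-ol (O/O cis drawn) | C=CC[C@@]1(O)C[C@H](OCc2ccccc2)C1 | intermediate
4 | [1-allyl-3-(benzyloxy)cyclobutoxy]triethylsilane (O/O cis drawn) | C=CC[C@@]1(O[Si](CC)(CC)CC)C[C@H](OCc2ccccc2)C1 | intermediate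
5 | hept-1-ene | C=CCCCCC | starting material
6 | {3-(benzyloxy)-1-[(2Z)-oct-2-en-1-yl]cyclobutoxy}triethylsilane (O/O cis drawn) | CCCCC/C=C\C[C@@]1(O[Si](CC)(CC)CC)C[C@H](OCc2ccccc2)C1 | intermediate
7 | 3-[(2Z)-oct-2-en-1-yl]-3-(triethylsilyloxy)cyclobutan-1-ol (O/O cis drawn) | CCCCC/C=C\C[C@@]1(O[Si](CC)(CC)CC)C[C@H](O)C1 | intermediate
8 | 3-[(2Z)-oct-2-en-1-yl]-3-(triethylsilyloxy)cyclobutan-1-one (achiral) | CCCCC/C=C\CC1(O[Si](CC)(CC)CC)CC(=O)C1 | intermediate
9 | lithium (3S)-3-[(2Z)-oct-2-en-1-yl]-3-(triethylsilyloxy)cyclobut-1-en-1-olate (not isolated) | CCCCC/C=C\C[C@@]1(O[Si](CC)(CC)CC)C=C(O[Li])C1 | intermediate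
10 | (3S)-3-[(2Z)-oct-2-en-1-yl]-1,3-bis(triethylsilyloxy)cyclobut-1-ene | CCCCC/C=C\C[C@@]1(O[Si](CC)(CC)CC)C=C(O[Si](CC)(CC)CC)C1 | intermediate
11 | (3S)-5,5-dibromo-3-[(2Z)-oct-2-en-1-yl]-1,3-bis(triethylsilyloxy)bicyclo[2.1.0]pentane (not isolated; drawn for carbene attack on the face of the C12 oxygen, the other face converges on the same product) | CCCCC/C=C\C[C@@]1(O[Si](CC)(CC)CC)[C@@H]2C(Br)(Br)[C@]2(O[Si](CC)(CC)CC)C1 | intermediate
12 | (4S)-2-bromo-4-[(2Z)-oct-2-en-1-yl]-4-(triethylsilyloxy)cyclopent-2-en-1-one | CCCCC/C=C\C[C@@]1(O[Si](CC)(CC)CC)C=C(Br)C(=O)C1 | intermediate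
13 | methyl hex-5-enoate | C=CCCCC(=O)OC | starting material
14 | (2Z)-but-2-ene-1,4-diol | OC/C=C\CO | starting material
15 | methyl (5Z)-7-hydroxyhept-5-enoate | OC/C=C\CCCC(=O)OC | intermediate
16 | methyl (5Z)-7-oxohept-5-enoate | O=C/C=C\CCCC(=O)OC | intermediate
17 | lithium (3S)-5-bromo-3-[(2Z)-oct-2-en-1-yl]-3-(triethylsilyloxy)cyclopenta-1,4-dien-1-olate (not isolated) | CCCCC/C=C\C[C@@]1(O[Si](CC)(CC)CC)C=C(Br)C(O[Li])=C1 | intermediate
18 | methyl (5Z,7S)-7-{(1R,2S)-4-bromo-2-[(2Z)-oct-2-en-1-yl]-5-oxo-2-(triethylsilyloxy)cyclopent-3-en-1-yl}-7-hydroxyhept-5-enoate | CCCCC/C=C\C[C@@]1(O[Si](CC)(CC)CC)C=C(Br)C(=O)[C@@H]1[C@H](/C=C\CCCC(=O)OC)O | intermediate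
19 | methyl (5Z,7S)-7-acetoxy-7-{(1R,2S)-4-bromo-2-[(2Z)-oct-2-en-1-yl]-5-oxo-2-(triethylsilyloxy)cyclopent-3-en-1-yl}hept-5-enoate | CCCCC/C=C\C[C@@]1(O[Si](CC)(CC)CC)C=C(Br)C(=O)[C@@H]1[C@H](/C=C\CCCC(=O)OC)OC(C)=O | intermediate
20 | 7-acetoxy-7,8-dihydrobromovulone I, methyl (5Z,7S)-7-acetoxy-7-{(1R,2S)-4-bromo-2-hydroxy-2-[(2Z)-oct-2-en-1-yl]-5-oxocyclopent-3-en-1-yl}hept-5-enoate | CCCCC/C=C\C[C@@]1(O)C=C(Br)C(=O)[C@@H]1[C@H](/C=C\CCCC(=O)OC)OC(C)=O | target

## Step count

- Total steps: 12.
- Longest linear sequence: 10 (steps 1–7 and 10–12).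

## Steps most likely to fail

**Step 7.**
- What may go wrong: the carbene also cyclopropanates C14=C15, tert-butoxide strips the enol silyl group before the carbene arrives, or the base attacks the bromoenone as it forms.
- Fallback, from 10 back to 12: carbon and bromine are brought in separately, still by a four-to-five ring enlargement.
  - Simmons–Smith methylenation (Et2Zn, CH2I2) of the enol ether bond of 10 should give the siloxybicyclo[2.1.0]pentane F1.
  - FeCl3 in DMF cleaves its central bond oxidatively (Saegusa-type enlargement) to the 3-chlorocyclopentanone F2.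
  - NaOAc in MeOH removes HCl to give the unbrominated cyclopentenone F3.
  - Nucleophilic epoxidation (t-BuOOH, DBU) touches only the electron-poor enone bond and gives the epoxy ketone F4.
  - MgBr2·OEt2 opens F4 at the carbonyl-activated, less hindered C10 to the bromohydrin F5, which loses water on mild treatment (MsCl, Et3N) to 12.

**Step 6.**
- What may go wrong: insufficient discrimination between the two enantiotopic CH2 groups of a 3,3-disubstituted ring, or loss of silanolate from the enolate before silylation.
- Fallback, from 8 back to 12: asymmetric deprotonation is replaced by resolution of the ketone.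
  - LDA/TESCl gives the racemic bis(silyloxy)cyclobutene F6.
  - F6 is taken through the conditions of step 7 to the racemic bromoenone F7.
  - Lithiated (S)-N,S-dimethyl-S-phenylsulfoximine adds to C9=O, and the two diastereomeric adducts are separated by chromatography.
  - The (12S)-configured β-hydroxysulfoximine F8 is thermolysed in refluxing toluene, which releases 12.

**Step 10.**
- What may go wrong: poor facial selectivity at C8 (attack anti to the bulky silyl ether instead of anti to the octenyl chain), Z to E isomerisation of the enal by the amine, or retro-aldol on work-up.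
- Fallback, from 12 back to 20: steric control is replaced by alkoxide-directed delivery.
  - HF·pyridine removes the silyl group first and gives the free hydroxy bromoenone F9.
  - Two equivalents of LDA at −78 °C form the dilithium alkoxide dienolate F10, in which the C12 alkoxide should bind the aldehyde and deliver it on its own face, and in which retro-aldol is blocked because C8 is already enolised.
  - Addition of 16 gives the 7,12-diol F11.
  - Ac2O/pyridine at 0 °C acetylates only the secondary C7–OH and gives 20 directly.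

Further compounds
F1 | step 7 | (3S)-3-[(2Z)-oct-2-en-1-yl]-1,3-bis(triethylsilyloxy)bicyclo[2.1.0]pentane (drawn for attack on the face of the C12 oxygen) | CCCCC/C=C\C[C@@]1(O[Si](CC)(CC)CC)[C@@H]2C[C@]2(O[Si](CC)(CC)CC)C1
F2 | step 7 | (4S)-3-chloro-4-[(2Z)-oct-2-en-1-yl]-4-(triethylsilyloxy)cyclopentan-1-one (C3 centre lost again) | CCCCC/C=C\C[C@@]1(O[Si](CC)(CC)CC)C(Cl)CC(=O)C1
F3 | step 7 | (4S)-4-[(2Z)-oct-2-en-1-yl]-4-(triethylsilyloxy)cyclopent-2-en-1-one | CCCCC/C=C\C[C@@]1(O[Si](CC)(CC)CC)C=CC(=O)C1
F4 | step 7 | (4S)-4-[(2Z)-oct-2-en-1-yl]-4-(triethylsilyloxy)-6-oxabicyclo[3.1.0]hexan-2-one (epoxide centres lost again) | CCCCC/C=C\C[C@@]1(O[Si](CC)(CC)CC)C2OC2C(=O)C1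
F5 | step 7 | (4S)-2-bromo-3-hydroxy-4-[(2Z)-oct-2-en-1-yl]-4-(triethylsilyloxy)cyclopentan-1-one (C2 and C3 centres lost again) | CCCCC/C=C\C[C@@]1(O[Si](CC)(CC)CC)C(O)C(Br)C(=O)C1
F6 | step 6 | rac-3-[(2Z)-oct-2-en-1-yl]-1,3-bis(triethylsilyloxy)cyclobut-1-ene | CCCCC/C=C\CC1(O[Si](CC)(CC)CC)C=C(O[Si](CC)(CC)CC)C1
F7 | step 6 | rac-2-bromo-4-[(2Z)-oct-2-en-1-yl]-4-(triethylsilyloxy)cyclopent-2-en-1-one | CCCCC/C=C\CC1(O[Si](CC)(CC)CC)C=C(Br)C(=O)C1
F8 | step 6 | (4S)-2-bromo-1-{[(S)-N-methyl-S-phenylsulfonimidoyl]methyl}-4-[(2Z)-oct-2-en-1-yl]-4-(triethylsilyloxy)cyclopent-2-en-1-ol (C1 centre lost again) | CCCCC/C=C\C[C@@]1(O[Si](CC)(CC)CC)C=C(Br)C(O)(C[S@@](=O)(=NC)c2ccccc2)C1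
F9 | step 10 | (4S)-2-bromo-4-hydroxy-4-[(2Z)-oct-2-en-1-yl]cyclopent-2-en-1-one | CCCCC/C=C\C[C@@]1(O)C=C(Br)C(=O)C1
F10 | step 10 | dilithium salt (C12 alkoxide, C8–C9 enolate) of F9 | CCCCC/C=C\C[C@@]1(O[Li])C=C(Br)C(O[Li])=C1
F11 | step 10 | methyl (5Z,7S)-7-{(1R,2S)-4-bromo-2-hydroxy-2-[(2Z)-oct-2-en-1-yl]-5-oxocyclopent-3-en-1-yl}-7-hydroxyhept-5-enoate | CCCCC/C=C\C[C@@]1(O)C=C(Br)C(=O)[C@@H]1[C@H](/C=C\CCCC(=O)OC)O
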